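**Retrosynthetic overview**

1. The ring B–ring C bond (C1'–C2) is made last, by Suzuki coupling of the ring B pinacol boronate with 2-iodo-5,7-bis(pivaloyloxy)chromone, followed by methanolysis of the pivalates; rings A and C come from phloroacetophenone by an enaminone ring closure.
2. The CMe2OH group goes back to a Weinreb amide on C2''. Because the Weinreb adduct stops at the ketone, the two methyl groups are added in two separate Grignard steps.
3. Key disconnection: the dihydrofuran ring (C2''–C3'' and O1''–C2'' bonds) by [4+1] annulation of 5-bromo-2-hydroxy-3-prenylbenzaldehyde with the chiral sulfonium ylide made from trans-2,5-dimethylthiolane and 2-bromo-N-methoxy-N-methylacetamide.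
4. Feature used: in the dihydrofuran ring O1''–C2''–C3''–C3a''–C7a'' fused to ring B, C3'' is a benzylic carbinol carbon ortho to O1'' (a former salicylaldehyde carbonyl carbon), and C2'' is a single carbon between O1'' and the acyl precursor of CMe2OH (a former ylide carbon).
5. Order of ring formation: ring B is bought as 4-bromophenol (C-prenylation, then ortho-formylation), the dihydrofuran ring closes in the key step, ring C is closed on ring A in the chromone branch, and the two halves are then joined.

Key step: step 6

trans-2,5-Dimethylthiolane is used as the enantiomer that induces the (2S,3S) configuration; the sense of induction of this ylide with a salicylaldehyde cannot be predicted with certainty and is to be established on the first run, either enantiomer of the sulfide being made the same way from the corresponding hexane-2,5-diol.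

**Route** (prenyl = 3-methylbut-2-en-1-yl)

Step 1
Reactants: 1 4-bromophenol; 2 prenyl bromide
Product: 3 4-bromo-2-prenylphenol
Conditions: NaH (1.05 equiv), toluene, 0 °C → rt; then 2 (1.0 equiv), rt
Reagents that add atoms: none
Why: Heterogeneous sodium 4-bromophenoxide in a non-polar solvent favours ortho C-allylation over O-allylation (Claisen-type C-alkylation of a phenoxide), the para position is blocked by bromine, and the neutral O-prenyl ether by-product is removed because it is not extracted into alkali.

Step 2
Reactants: 3 4-bromo-2-prenylphenol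
Product: 4 5-bromo-2-hydroxy-3-prenylbenzaldehyde
Conditions: MgCl2 (2 equiv), Et3N (4 equiv), (CH2O)n (6 equiv), MeCN, reflux; then 1 M HCl
Reagents that add atoms: formaldehyde (as paraformaldehyde), C=O
Why: Magnesium-mediated ortho-formylation (Casnati–Skattebøl reaction) delivers formaldehyde inside the magnesium phenoxide chelate to the only free ortho position and a second formaldehyde oxidises the benzylic alkoxide by hydride transfer, under conditions that leave the prenyl alkene and the aryl bromide untouched.

Step 3
Reactants: 5 hexane-2,5-diol (C2-symmetric, one enantiomer)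
Product: 6 hexane-2,5-diyl dimethanesulfonate (C2-symmetric)
Conditions: MsCl (2.4 equiv), Et3N (3 equiv), CH2Cl2, −20 → 0 °C
Reagents that add atoms: methanesulfonyl chloride, CS(=O)(=O)Cl
Why: Mesylation of a secondary diol reacts only at the O–H bonds, so both carbinol carbons keep their configuration.

Step 4
Reactants: 6 hexane-2,5-diyl dimethanesulfonate (C2-symmetric)
Product: 7 trans-2,5-dimethylthiolane
Conditions: Na2S·9H2O (1.2 equiv), EtOH, rt → 40 °C
Reagents that add atoms: sodium sulfide, [Na+].[Na+].[S-2]
Why: Double SN2 displacement by sulfide, the second one a 5-exo-tet ring closure, inverts both centres and so converts the enantiopure dimesylate into a single enantiomer of the trans thiolane.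

Step 5
Reactants: 7 trans-2,5-dimethylthiolane; 8 2-bromo-N-methoxy-N-methylacetamide
Product: 9 trans-1-{2-[methoxy(methyl)amino]-2-oxoethyl}-2,5-dimethylthiolan-1-ium bromide
Conditions: concentrated acetone, rt, 48 h; triturate with Et2O
Reagents that add atoms: none
Why: S-alkylation of a dialkyl sulfide by an α-bromo amide (sulfonium salt formation by SN2) gives a single salt, because the two faces of sulfur in the C2-symmetric thiolane are equivalent and sulfur is therefore not a stereocentre.

Step 6
Reactants: 4 5-bromo-2-hydroxy-3-prenylbenzaldehyde; 9 sulfonium bromide (1.2 equiv, the enantiomer giving (2S,3S)-12)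
Product: 12 (2S,3S)-5-bromo-3-hydroxy-N-methoxy-N-methyl-7-prenyl-2,3-dihydrobenzofuran-2-carboxamide (trans), via sulfonium ylide 10 (not isolated), via hydroxysulfonium phenolate 11 (not isolated)
Conditions: Cs2CO3 (2.5 equiv), MeCN, −20 → 0 °C; sulfide 7 recovered; 12 recrystallised if its enantiomeric purity needs raising
Reagents that add atoms: none
Why: Cs2CO3 turns 4 into its phenolate and 9 into the amide-stabilised ylide 10, whose carbon adds reversibly to the aldehyde carbon (C2–C3 bond) to give, after proton transfer, hydroxysulfonium phenolate 11, and the phenolate oxygen then displaces the thiolane at the former ylide carbon with inversion (O1–C2 bond), which releases sulfide 7 for recovery. The closest known reaction type is the sulfur-ylide [4+1] annulation of salicylaldehydes to trans-2-acyl-2,3-dihydrobenzofuran-3-ols, and control by a chiral sulfide is carried over from the chiral-ylide annulations of salicyl imines and o-quinone methides and from chiral amide-ylide epoxidations of aldehydes. The dihydrofuran ring closes by 5-exo-tet substitution. C2 is controlled by the C2-symmetric thiolane, whose methyl groups differentiate the two faces of the ylide carbon in the adduct that cyclises, and C3 is controlled by C2, because the addition is reversible and only the adduct that places amide and hydroxyl trans on the forming ring closes quickly. The step needs attack at the carbonyl carbon in preference to O-alkylation of the phenolate, which the preformed sulfonium salt secures since no free bromoacetamide is present and the salt is deprotonated faster than it is dealkylated, and it needs the prenyl alkene and the aryl bromide to stay inert, which they are towards a stabilised ylide and a carbonate base.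

Step 7
Reactants: 12 Weinreb amide
Product: 13 1-[(2S,3S)-5-bromo-3-hydroxy-7-prenyl-2,3-dihydrobenzofuran-2-yl]ethan-1-one
Conditions: MeMgBr (3 equiv), THF, −40 → 0 °C; cold sat. aq. NH4Cl; used crude
Reagents that add atoms: methylmagnesium bromide, C[Mg]Br
Why: Weinreb ketone synthesis, in which the first equivalent of Grignard reagent deprotonates the 3-hydroxyl and the second adds to the amide to give a chelated tetrahedral adduct that does not collapse before the cold quench, so the reaction stops at the methyl ketone with C2 and C3 untouched.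

Step 8
Reactants: 13 methyl ketone
Product: 14 (2S,3S)-5-bromo-2-(2-hydroxypropan-2-yl)-7-prenyl-2,3-dihydrobenzofuran-3-ol
Conditions: CeCl3 (anhydrous, 3 equiv), MeMgBr (3 equiv), THF, −78 °C; aq. NH4Cl
Reagents that add atoms: methylmagnesium bromide, C[Mg]Br
Why: Grignard addition to the ketone in the presence of CeCl3, which suppresses enolisation at C2 and retro-aldol opening of the aldolate, gives the tertiary carbinol without a new stereocentre because both carbinol substituents are methyl.

Step 9
Reactants: 14 bromo diol
Product: 15 (2S,3S)-2-(2-hydroxypropan-2-yl)-7-prenyl-5-(4,4,5,5-tetramethyl-1,3,2-dioxaborolan-2-yl)-2,3-dihydrobenzofuran-3-ol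
Conditions: B2pin2 (1.3 equiv), PdCl2(dppf) (5 mol %), KOAc (3 equiv), 1,4-dioxane, 85 °C
Reagents that add atoms: bis(pinacolato)diboron, CC1(C)OB(OC1(C)C)B1OC(C)(C)C(C)(C)O1
Why: Miyaura borylation of an aryl bromide with KOAc as a mild base tolerates the free secondary and tertiary hydroxyl groups and the trisubstituted alkene.

Step 10
Reactants: 16 2',4',6'-trihydroxyacetophenone (dried)
Product: 17 2'-hydroxy-4',6'-bis(pivaloyloxy)acetophenone
Conditions: PivCl (2.1 equiv), Et3N (2.3 equiv), CH2Cl2, −10 → 0 °C
Reagents that add atoms: pivaloyl chloride, CC(C)(C)C(=O)Cl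
Why: O-acylation of the two most accessible phenols with an acid chloride and amine base stops at the diester because the remaining ortho hydroxyl is hydrogen-bonded to the acetyl carbonyl and is hindered.

Step 11
Reactants: 17 2'-hydroxy-4',6'-bis(pivaloyloxy)acetophenone
Product: 19 5,7-bis(pivaloyloxy)-4H-chromen-4-one, via enaminone 18 (not isolated)
Conditions: Me2NCH(OMe)2 (2 equiv), toluene, 85 °C; evaporate; then conc. HCl (2 equiv), CH2Cl2, rt
Reagents that add atoms: N,N-dimethylformamide dimethyl acetal, COC(OC)N(C)C
Why: Enaminone chromone synthesis, in which condensation of the methyl ketone with the amide acetal gives the (E)-enaminone and acid then promotes conjugate addition of the ortho hydroxyl and loss of dimethylamine (6-endo-trig addition–elimination) to close the pyranone ring, the pivalates being stable to both stages.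

Step 12
Reactants: 19 5,7-bis(pivaloyloxy)-4H-chromen-4-one
Product: 21 2-iodo-5,7-bis(pivaloyloxy)-4H-chromen-4-one, via chromen-2-ylzinc chloride 20 (not isolated)
Conditions: TMPZnCl·LiCl (1.2 equiv; TMP = 2,2,6,6-tetramethylpiperidide), THF, −30 → 25 °C, no added Lewis acid; then I2 (1.3 equiv), 0 °C
Reagents that add atoms: iodine, II
Why: Deprotonative zincation with TMPZnCl·LiCl in the absence of an added Lewis acid removes the most acidic vinylic proton, at C2 next to the ring oxygen, and gives an ester-tolerant organozinc that iodine converts into the 2-iodide (iodolysis).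

Step 13
Reactants: 15 aryl pinacol boronate; 21 2-iodo-5,7-bis(pivaloyloxy)chromone
Product: 22 5,7-bis(pivaloyloxy)-2-[(2S,3S)-3-hydroxy-2-(2-hydroxypropan-2-yl)-7-prenyl-2,3-dihydrobenzofuran-5-yl]-4H-chromen-4-one
Conditions: Pd(PPh3)4 (5 mol %), K3PO4 (2 equiv), 1,4-dioxane/H2O 9:1, 60 °C
Reagents that add atoms: none
Why: Suzuki–Miyaura coupling, in which the 2-iodochromone as a vinylogous acyl iodide undergoes fast oxidative addition, so that coupling with the electron-rich aryl boronate should outrun hydrolysis of the iodide or of the pivalates at moderate temperature with a weak base.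

Step 14
Reactants: 22 bis-pivalate flavone
Product: 23 5,7-dihydroxy-2-[(2S,3S)-3-hydroxy-2-(2-hydroxypropan-2-yl)-7-prenyl-2,3-dihydrobenzofuran-5-yl]-4H-chromen-4-one (target)
Conditions: K2CO3 (3 equiv), MeOH/THF 3:1, 0 °C → rt; then aq. NH4Cl
Reagents that add atoms: none
Why: Base-mediated methanolysis (transesterification) of the two aryl pivalates releases the acidic 5- and 7-phenols under conditions that touch neither the acid-sensitive benzylic carbinol nor the prenyl group.

**Compound list**

1 | 4-bromophenol | Oc1ccc(Br)cc1 | starting material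
2 | prenyl bromide (1-bromo-3-methylbut-2-ene) | CC(C)=CCBr | starting material
3 | 4-bromo-2-(3-methylbut-2-en-1-yl)phenol | CC(C)=CCc1cc(Br)ccc1O | intermediate
4 | 5-bromo-2-hydroxy-3-(3-methylbut-2-en-1-yl)benzaldehyde | CC(C)=CCc1cc(Br)cc(C=O)c1O | intermediate
5 | hexane-2,5-diol (C2-symmetric, one enantiomer) | CC(O)CCC(C)O | starting material
6 | hexane-2,5-diyl dimethanesulfonate (C2-symmetric) | CC(OS(C)(=O)=O)CCC(C)OS(C)(=O)=O | intermediate
7 | trans-2,5-dimethylthiolane (one enantiomer; the SMILES of 5–7, 9–11 and F4 omit the stereocentres of the thiolane and its precursors) | CC1CCC(C)S1 | intermediate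
8 | 2-bromo-N-methoxy-N-methylacetamide | CON(C)C(=O)CBr | starting material
9 | trans-1-{2-[methoxy(methyl)amino]-2-oxoethyl}-2,5-dimethylthiolan-1-ium bromide | CC1CCC(C)[S+]1CC(=O)N(C)OC.[Br-] | intermediate
10 | sulfonium ylide of 9 (ylide carbon between sulfur and the amide carbonyl) | CC1CCC(C)[S+]1[CH-]C(=O)N(C)OC | intermediate
11 | trans-1-{(1R,2S)-2-(5-bromo-2-oxido-3-prenylphenyl)-2-hydroxy-1-[methoxy(methyl)carbamoyl]ethyl}-2,5-dimethylthiolan-1-ium (zwitterion) | CC(C)=CCc1cc(Br)cc([C@H](O)[C@H](C(=O)N(C)OC)[S+]2C(C)CCC2C)c1[O-] | intermediate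
12 | (2S,3S)-5-bromo-3-hydroxy-N-methoxy-N-methyl-7-(3-methylbut-2-en-1-yl)-2,3-dihydro-1-benzofuran-2-carboxamide | CC(C)=CCc1cc(Br)cc2c1O[C@H](C(=O)N(C)OC)[C@H]2O | intermediate
13 | 1-[(2S,3S)-5-bromo-3-hydroxy-7-(3-methylbut-2-en-1-yl)-2,3-dihydro-1-benzofuran-2-yl]ethan-1-one | CC(C)=CCc1cc(Br)cc2c1O[C@H](C(C)=O)[C@H]2O | intermediate
14 | (2S,3S)-5-bromo-2-(2-hydroxypropan-2-yl)-7-(3-methylbut-2-en-1-yl)-2,3-dihydro-1-benzofuran-3-ol | CC(C)=CCc1cc(Br)cc2c1O[C@H](C(C)(C)O)[C@H]2O | intermediate
15 | (2S,3S)-2-(2-hydroxypropan-2-yl)-7-(3-methylbut-2-en-1-yl)-5-(4,4,5,5-tetramethyl-1,3,2-dioxaborolan-2-yl)-2,3-dihydro-1-benzofuran-3-ol | CC(C)=CCc1cc(B3OC(C)(C)C(C)(C)O3)cc2c1O[C@H](C(C)(C)O)[C@H]2O | intermediate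
16 | 2',4',6'-trihydroxyacetophenone | CC(=O)c1c(O)cc(O)cc1O | starting material
17 | 2'-hydroxy-4',6'-bis(pivaloyloxy)acetophenone | CC(=O)c1c(O)cc(OC(=O)C(C)(C)C)cc1OC(=O)C(C)(C)C | intermediate
18 | (E)-3-(dimethylamino)-1-[2-hydroxy-4,6-bis(pivaloyloxy)phenyl]prop-2-en-1-one | CN(C)/C=C/C(=O)c1c(O)cc(OC(=O)C(C)(C)C)cc1OC(=O)C(C)(C)C | intermediate
19 | 5,7-bis(pivaloyloxy)-4H-chromen-4-one | O=c1ccoc2cc(OC(=O)C(C)(C)C)cc(OC(=O)C(C)(C)C)c12 | intermediate
20 | [4-oxo-5,7-bis(pivaloyloxy)-4H-chromen-2-yl]zinc chloride | O=c1cc([Zn]Cl)oc2cc(OC(=O)C(C)(C)C)cc(OC(=O)C(C)(C)C)c12 | intermediate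
21 | 2-iodo-5,7-bis(pivaloyloxy)-4H-chromen-4-one | O=c1cc(I)oc2cc(OC(=O)C(C)(C)C)cc(OC(=O)C(C)(C)C)c12 | intermediate
22 | 5,7-bis(pivaloyloxy)-2-[(2S,3S)-3-hydroxy-2-(2-hydroxypropan-2-yl)-7-(3-methylbut-2-en-1-yl)-2,3-dihydro-1-benzofuran-5-yl]-4H-chromen-4-one | CC(C)=CCc1cc(-c2cc(=O)c3c(OC(=O)C(C)(C)C)cc(OC(=O)C(C)(C)C)cc3o2)cc2c1O[C@H](C(C)(C)O)[C@H]2O | intermediate
23 | 5,7-dihydroxy-2-[(2S,3S)-3-hydroxy-2-(2-hydroxypropan-2-yl)-7-(3-methylbut-2-en-1-yl)-2,3-dihydro-1-benzofuran-5-yl]-4H-chromen-4-one | CC(C)=CCc1cc(-c2cc(=O)c3c(O)cc(O)cc3o2)cc2c1O[C@H](C(C)(C)O)[C@H]2O | target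

**Step count and risks**

Total step count: 14.
Longest linear sequence: 9 steps (3, 4, 5, 6, 7, 8, 9, 13, 14), counted through the auxiliary sulfide; along the carbon skeleton from 4-bromophenol it is 8 steps (1, 2, 6, 7, 8, 9, 13, 14).

The three steps most likely to fail:

Step 6. Three processes may spoil it: weak facial discrimination by the thiolane-derived ylide; a detour through the Corey–Chaykovsky channel, in which the alkoxide closes to a glycidic amide that the phenolate then opens, so that C2 is inverted twice instead of once and the enantiomeric excess is eroded; and O-alkylation of the phenolate by the sulfonium salt. Fallback: setting out from aldehyde 4 and bromoacetamide 8, dimethyl sulfide and 8 would give [2-(methoxy(methyl)amino)-2-oxoethyl]dimethylsulfonium bromide F1. Its ylide (Cs2CO3, MeCN) should give, by the achiral form of the annulation, the racemic trans-5-bromo-3-hydroxy-N-methoxy-N-methyl-7-prenyl-2,3-dihydrobenzofuran-2-carboxamide F2. Preparative chromatography on a chiral stationary phase would then separate the (2S,3S) enantiomer, which is compound 12 and rejoins the route there, from the (2R,3R) enantiomer of 12 F3.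

Step 8. The magnesium aldolate of the β-hydroxy ketone may open by retro-aldol reaction, or the ketone may enolise at C2, which leads to epimerisation and then dehydration to the aromatic benzofuran, before the methyl group adds; the same lability threatens the isolation of 13 in step 7. Fallback: setting out from aldehyde 4 and sulfide 7 (the enantiomer that delivers (2S,3S)-F5), S-alkylation of 7 with methyl bromoacetate would give trans-1-(2-methoxy-2-oxoethyl)-2,5-dimethylthiolan-1-ium bromide F4. Annulation with 4 under the conditions of step 6 would give methyl (2S,3S)-5-bromo-3-hydroxy-7-prenyl-2,3-dihydrobenzofuran-2-carboxylate F5. Excess MeMgBr with CeCl3 at −78 °C would then add both methyl groups in one flask, the ketone being consumed as it forms and never isolated, and the route is rejoined at carbinol 14.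

Step 13. Hydrolytic addition–elimination at C2 of the iodochromone, premature loss of a pivalate and protodeboronation may compete with transmetalation. Fallback: setting out from bromide 14 and chromone 19, the organozinc 20 would be generated as in step 12 but not quenched with iodine, and used in excess (3 equiv, to absorb the two hydroxyl protons). It would be coupled directly with 14 in a Negishi reaction (Pd(OAc)2, SPhos, THF, 50 °C), a base-free coupling that leaves the pivalates intact and needs neither the boronate nor the iodide. The route is rejoined at bis-pivalate 22, and no compound outside the compound list is made (new compounds: none F0).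

**Further compounds**

F1 | step 6 | [2-(methoxy(methyl)amino)-2-oxoethyl]dimethylsulfonium bromide | C[S+](C)CC(=O)N(C)OC.[Br-]
F2 | step 6 | racemic trans-5-bromo-3-hydroxy-N-methoxy-N-methyl-7-prenyl-2,3-dihydrobenzofuran-2-carboxamide (1:1 mixture of the (2S,3S) and (2R,3R) enantiomers) | CC(C)=CCc1cc(Br)cc2c1O[C@H](C(=O)N(C)OC)[C@H]2O.CC(C)=CCc1cc(Br)cc2c1O[C@@H](C(=O)N(C)OC)[C@@H]2O
F3 | step 6 | (2R,3R)-5-bromo-3-hydroxy-N-methoxy-N-methyl-7-prenyl-2,3-dihydrobenzofuran-2-carboxamide (enantiomer of 12) | CC(C)=CCc1cc(Br)cc2c1O[C@@H](C(=O)N(C)OC)[C@@H]2O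
F4 | step 8 | trans-1-(2-methoxy-2-oxoethyl)-2,5-dimethylthiolan-1-ium bromide | CC1CCC(C)[S+]1CC(=O)OC.[Br-]
F5 | step 8 | methyl (2S,3S)-5-bromo-3-hydroxy-7-prenyl-2,3-dihydrobenzofuran-2-carboxylate | CC(C)=CCc1cc(Br)cc2c1O[C@H](C(=O)OC)[C@H]2O
F0 | step 13 | none | none
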